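The time allowed is 1.0 min, and in it the substrate, the limiting reagent of this flask, can react with no more coupling partner than has dissolved from the solid reagent.

    substrate + coupling partner → other mono adduct (k1 = 3.74 L mol⁻¹ s⁻¹)
    coupling partner + single product → bis adduct (k2 = 2.54 L mol⁻¹ s⁻¹)
    solid reagent ⇌ coupling partner, rate k3*(cs3 - [coupling partner]) while solid is left; crystals form when [coupling partner] > cs3 (cs3 = 2.3 mM, k3 = 0.182 s⁻¹)
    substrate + coupling partner → single product (k4 = 5.31 L mol⁻¹ s⁻¹)
    coupling partner + other mono adduct → bis adduct (k5 = 6.75 L mol⁻¹ s⁻¹)
    single product ⇌ isomer of the product (K6 = 5.5, k6 = 6.17 × 10⁻⁴ s⁻¹)

substrate 0.029 M; solid reagent 2.00 equiv; time 1.0 min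

- solid reagent is a solid; its amount is given per volume of the solution
- at the start none of the solid reagent is in solution
- run time (flask): 1.0 min

- amount of single product at 1.0 min, in percent of the substrate charged
- the change that raises the amount of single product at 1.0 min, in percent of the substrate charged most ("none" if none brings more than 2 percentage points) (eta / theta / none)
- amount of single product at 1.0 min, in percent of the substrate charged, after theta

- eta: doubling the solubility in step 3, all else as stated
- theta: doubling the dissolution coefficient of step 3, all else as stated

We write the balance of the substrate first: it falls by its two additions together, and a share of 58.7% of what reacts becomes single product, so the run hangs on [coupling partner]. With 2.00 equiv of solid against the 86.6% of the substrate that dissolving can deliver at most by then, we take solid as present throughout.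

Dissolving feeds the solution, and the substrate captures the partner with a constant of 0.262 s⁻¹ at the charge, faster than the dissolution coefficient 0.182 s⁻¹. Setting feed equal to capture gives [coupling partner] over the solubility as dissolution coefficient divided by the sum of dissolution coefficient and capture constant, which is 40.9%. This saturation fraction, the share of the solubility at which dissolving just pays for capture, is what we carry.

Holding [coupling partner] level makes the substrate decay pseudo-first-order. We multiply the share above by the substrate reacted, then by what survives bis addition at the mean age of the product, and set up our table:

- as stated: fraction 40.9%, [coupling partner] 0.942 mM, single product 21.9%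
- eta: fraction 40.9%, [coupling partner] 1.88 mM, single product 32.6%
- theta: fraction 58.1%, [coupling partner] 1.34 mM, single product 27.3%

Reading down the second column, eta leaves the fraction as it was and carries the level up to twice its value. Theta raises the fraction, but the level grows by a factor of 1.42, so eta stands above theta in the last column.

The forecast stood at 21.9% (20.5% to 23.5%), at 27.3% (25.5% to 29%) after theta, and on eta, with the ground that “Doubling the solubility doubles the driving force”.

The flask gives 21.9%, and 27.2% after theta, while eta gains 11 percentage points against 5.4 points for theta, so the choice is eta. In the flask as stated the dissolved coupling partner read 43.8% of saturation at 0.500 min, when the substrate stood at 78.3%, and our fraction reckoned with that substrate instead of the charge is 47.0%. Carried to a neighbour flask with 0.0073 M of substrate, equivalents and time held, the fraction becomes 73.4% and the level 1.69 mM, and the same factors give 31.0% of single product; that neighbour flask read 29.6%.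

The numbers of this flask were set for the occasion; what happens was integrated by code.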